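| flask | substrate | reagent | initiator | remark | time |
|---|---|---|---|---|---|
| zeta | 0.67 M | 1 M | 5.7 mM | run made earlier |  |
| epsilon | 1 M | 0.50 M | 5.7 mM | run made earlier |  |
| east | 1.0 M | 1.00 M | 5.7 mM |  | 40 h |
| north | 1.0 M | 1.00 M | 1.5 mM |  | 20 h |

- zeta (time / h: target / %, substrate / %): 2.00: 88.0, 10.6; 4.00: 95.7, 1.2; 6.00: 97.5, 0.6; 8.00: 96.7, 0.8
- epsilon (time / h: target / %, substrate / %): 0.667: 39.1, 60.9; 1.33: 48.7, 48.5; 3.00: 45.8, 46.6; 8.00: 40.7, 40.3

(each reading ± 0.5 percentage points)

- no earlier run changes the charge of initiator; that part of a forecast is a guess

- the winner by amount of target, in percent of the substrate charged; "neither" if no more than 2 percentage points parts them (east / north / neither)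
- how much target is there at the end, in percent of the substrate charged: east
- how much target is there at the end, in percent of the substrate charged: north

The leftover substrate in the epsilon run shows the cost. From 1.33 h to 8.00 h substrate falls from 48.5 % to 40.3 % and target from 48.7 % to 40.7 %, so I read the two as consuming each other, one for one. With the two about equal, the reciprocal of concentration climbs steadily. I read from that climb a side time constant at the charge of east and north, the time in which the reciprocal gains one over the charge: τ_side = 15.9 h.

Zeta gives the main clock. By the readings, substrate shrinks by a factor 9.43 up to 2.00 h and by a further 8.83 from there to 4.00 h, though by the target reading reagent stands at 0.410 M after the first stretch. So I take the loss of substrate in zeta as first order in substrate (pseudo-first-order), and read τ_main = 0.891 h.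

Two versions solve in the head. With an instant main step, substrate never meets target, and target ends at the full charge. With a main step far slower than the side step, each target made meets substrate and is taken, and target ends near nothing. I place east near the first version, as τ_main is far shorter than τ_side, so I integrate the overlap:

c_substrate = c_charge · exp(−t/τ_main), c_target = c_charge − c_substrate

side events = ∫ c_substrate · c_target dt / (τ_side · c_charge) = c_charge · τ_main / (2 · τ_side)

Each event takes 2 units of the charge, so the side share of east is τ_main/τ_side = 5.61 %.

By this reckoning east ends at 94.4 %. For north I guess that the rate goes with the root of initiator, so τ_main = 1.74 h, the share is 10.9 %, and target ends at 89.1 %. Both times asked far exceed these two values of τ_main.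

The forecast names east, with east at 90 % (83 % to 94 %) and north at 77 % (58 % to 88 %), both lower than mine. Its grounds for north: “side loss roughly doubles, and conversion may stall”.

East ends at 95.0 % and north at 90.9 %.

    substrate + target → side product (k = 0.00100 L mol⁻¹ min⁻¹)
    reagent + first chain carrier → target + second chain carrier (k = 1.70 × 10⁵ L mol⁻¹ min⁻¹)
    2 second chain carrier → ended chains (k = 5.00 × 10⁷ L mol⁻¹ s⁻¹)
    substrate + second chain carrier → by-product + first chain carrier (k = 1.80 × 10⁵ L mol⁻¹ s⁻¹)
    substrate + initiating radical → capped initiator + first chain carrier (k = 3.20 × 10⁵ L mol⁻¹ s⁻¹)
    initiator → 2 initiating radical (k = 1.60 × 10⁻⁶ min⁻¹)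

The remainder of each charge stands as side product, 4.96 % in east and 9.10 % in north, where the side share gave 5.61 % and 10.9 %. For the neighbour flask, east with 0.0014 M of initiator, the same share with the root rule gives 11.3 %; that flask holds 9.38 % of side product.

The runs are simulated on assumed constants, noise included.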